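**Proposed synthesis of (2S)-2-(3-hydroxy-5-methoxyphenyl)-8-(3-methylbut-2-en-1-yl)-3,4-dihydro-2H-chromene-5,7-diol (CNP0173255.1)**

Numbering used for all bicyclic compounds: O1, C2, C3, C4, C4a, C5, C6, C7, C8, C8a; B-ring carbons C1'–C6'; prenyl carbons C1''–C5''. The SMILES was re-read: the stereocentre is C2 and its descriptor is (S).

## Analysis of the target

The target is a flavan: a 3,4-dihydro-2H-chromene with a 3-hydroxy-5-methoxyphenyl ring (B ring) at C2, free hydroxyls at C5 and C7, and a prenyl chain at C8. C2 is the only stereocentre, (S). It is a benzylic ether carbon bound to O1, C3H2 and C1', and C3 and C4 are plain methylenes, so no neighbouring group can control or relay its configuration. Ring A is a phloroglucinol (oxygen at C5, C7 and C8a) with carbon substituents at C4a and C8 and hydrogen at C6. C6 and C8 are electronically alike, so a late electrophilic prenylation cannot decide between them. The sensitive groups are the trisubstituted prenyl alkene (hydrogenation, acid-induced cyclisation onto O7), the electron-rich triphenol (oxidation) and the benzylic C2–O1 bond (hydrogenolysis). The B-ring methyl ether must stay while three phenols are unveiled. The difficulty is therefore threefold: an isolated stereocentre, redox changes that must spare the prenyl group, and the C8/C6 regiochemistry. The feature the strategy uses is that C2 is bound to O1 and, in the 2H-chromene series, is the electrophilic carbon of a planar 1-benzopyrylium ion. The C2–C1' bond is also the only bond between the two aromatic halves. A racemic C2 acetal can therefore be funnelled through that cation into one configuration while the B ring is attached.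

## Retrosynthetic reasoning

**21 to 20 (O–H bonds).** The three phenols of target 21 are traced back to the three methoxymethyl ethers of flavan 20. These acetal groups survive hydride, organolithium and Ni(0) chemistry and leave under mild acid that does not touch the C5' methyl ether. The forward step must cleave three acetals without protonating the prenyl alkene.

**20 to 19 (C3–H and C4–H bonds).** Flavan 20 is traced back to the 2H-chromene 19 with a C3=C4 double bond. Only in the unsaturated series is C2 the terminus of a benzopyrylium ion, which the key step needs. The forward step must add hydrogen to the cis-disubstituted C3=C4 bond, leave the trisubstituted prenyl alkene alone, and cause neither hydrogenolysis of C2–O1 nor alkene migration. A metal-free concerted hydrogen transfer is therefore chosen.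

**19 to 12 + 17 (the C2–C1' bond, key disconnection).** This is the only bond between the two halves, and C2 is the only stereocentre. Cutting here gives the racemic acetal 12 and the arylboronic acid 17. The forward reaction ionises 12 to an achiral cation (18) and lets a chiral nickel catalyst choose the face of aryl transfer. The stereocentre is thus set in the same operation that joins the fragments, and both enantiomers of 12 are used.

**12 to 10 (C2–OEt and C2–H bonds).** Acetal 12 is a reduced coumarin. Lactone 10 is reduced to lactol 11 and acetalised. The coumarin is a stable carrier of the A/C bicycle, and the forward step only has to stop the reduction at the lactol stage.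

**10 to 5 + 6 (C3=C4, C8–C1'' and O1–C2 bonds).** The coumarin is opened into aldehyde 5 and ylide 6. An olefination (7), an aromatic [3,3] shift of the tertiary allyl group from oxygen to carbon (8), E/Z isomerisation (9) and lactonisation rebuild it. The ether oxygen of 5 is the future O1, and its only free ortho carbon is the future C8. The rearrangement can deliver the prenyl group nowhere else, so the C8/C6 question is settled by connectivity and not by selectivity.

**5 to 4 to 2 + 3, and 2 to 1.** The tertiary allyl ether 5 comes from the propargyl ether 4 by semihydrogenation. Ether 4 comes from O-alkylation of the one free, chelated hydroxyl of 2 with the propargylic chloride 3. Compound 2 comes from the commercial aldehyde 1 by protection of its two non-chelated hydroxyls.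

**17 to 14 to 13 (C–B bond).** The boronic acid 17 comes from the aryl bromide 14 by halogen–metal exchange (15) and borylation (16). Bromide 14 is the protected form of commercial bromophenol 13.

## Alternatives that were turned down

**Alternative 1: the textbook chalcone–flavanone route (O1–C2 by oxa-Michael closure, then removal of the C4 carbonyl).** A Claisen–Schmidt condensation would give chalcone A1, and cyclisation would give flavanone A2. The closure is reversible through retro-oxa-Michael opening, so C2 of A2 is formed under equilibrating conditions and stays labile to base. The 6'-oxygen substituent next to the enone also lowers the reactivity that asymmetric catalysts need. The C4 carbonyl then has to be taken out by two redox steps (reduction, then benzylic deoxygenation), and hydrogenolysis or ionic reduction would endanger the prenyl alkene. The route is linear, sets the stereocentre early on a labile intermediate, and has a step count no lower than the chosen one.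

**Alternative 2: three-component ortho-quinone methide cycloaddition (C4–C3 and O1–C2 in one [4+2]).** Salicyl alcohol A3 would give the ortho-quinone methide A4, which would add styrene A5 to form the flavan at the correct oxidation level. This is the shortest way to the skeleton and needs no reduction. It was turned down on stereocontrol. The methide carbon of A4 is unsubstituted, and A5 carries no hydrogen-bond donor next to the alkene, so a chiral acid has no point of contact with either partner in the transition state. The thermal reaction would give racemate and call for a resolution. A4 is also prone to self-condensation, and A3 takes as many steps to make as 12.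

**Alternative 3: asymmetric hydrogenation of a flav-2-ene (C2 set by C–H bond formation).** The 2-aryl-4H-chromene A6 would be hydrogenated with a chiral iridium N,P catalyst to give flavan A7. The C2=C3 enol ether of A6 and a prenyl alkene are both trisubstituted olefins of the class these catalysts reduce, so the prenyl group could not be present. It would have to be introduced on A7 afterwards, where C6 and C8 are each flanked by two oxygens and the B ring offers further activated positions. The outcome would be regioisomer mixtures and extra steps.

Key step: step 8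

Assumption on the chemistry: whichever enantiomer of the TADDOL-derived phosphonite delivers the (2S)-product is used in step 8.

## Route

Step 1
Reactants: 1 2,4,6-trihydroxybenzaldehyde
Product: 2 2-hydroxy-4,6-bis(methoxymethoxy)benzaldehyde
Conditions: MOMCl (2.2 equiv), i-Pr2NEt, CH2Cl2, 0 °C
Reagents that add atoms: chloromethyl methyl ether, COCCl
Why: O-alkylation (MOM ether formation); once one ortho hydroxyl is alkylated, the remaining one is locked in a hydrogen bond to the aldehyde and is the least nucleophilic, so the reaction should stop at the 4,6-bis-ether.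

Step 2
Reactants: 2 2-hydroxy-4,6-bis(methoxymethoxy)benzaldehyde; 3 3-chloro-3-methylbut-1-yne
Product: 4 4,6-bis(methoxymethoxy)-2-[(2-methylbut-3-yn-2-yl)oxy]benzaldehyde
Conditions: 3 (3 equiv), DBU, CuCl2·2H2O (1 mol%), MeCN, 0 °C → rt
Reagents that add atoms: none
Why: Copper-catalysed propargylic substitution of a tertiary propargylic chloride by a phenoxide, the standard entry to aryl 1,1-dimethylpropargyl ethers; only one hydroxyl is free, so the ether oxygen is fixed as the future O1.

Step 3
Reactants: 4 4,6-bis(methoxymethoxy)-2-[(2-methylbut-3-yn-2-yl)oxy]benzaldehyde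
Product: 5 4,6-bis(methoxymethoxy)-2-[(2-methylbut-3-en-2-yl)oxy]benzaldehyde
Conditions: H2 (1 atm), Lindlar catalyst, quinoline, EtOAc, rt
Reagents that add atoms: none
Why: Lindlar semihydrogenation of a terminal alkyne to the alkene; the poisoned catalyst should leave the aldehyde and the aryl ethers untouched, and 5 is used without storage because tertiary allyl aryl ethers rearrange easily.

Step 4
Reactants: 5 4,6-bis(methoxymethoxy)-2-[(2-methylbut-3-en-2-yl)oxy]benzaldehyde; 6 ethyl (triphenylphosphoranylidene)acetate
Product: 10 5,7-bis(methoxymethoxy)-8-(3-methylbut-2-en-1-yl)-2H-chromen-2-one, via Wittig cinnamate ether 7 (not isolated), via (E)-hydroxycinnamate 8 (not isolated), via (Z)-hydroxycinnamate 9 (not isolated)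
Conditions: 6 (1.3 equiv), PhNEt2, 90 °C then 210 °C
Reagents that add atoms: none
Why: Wittig olefination, aromatic Claisen rearrangement and lactonisation in one pot, the classical coumarin synthesis from salicylaldehydes and a stabilised ylide in hot N,N-diethylaniline, extended by the known tandem Claisen variant for 8-allylcoumarins. The [3,3] shift can only go to the single ortho carbon that bears hydrogen and turns the 1,1-dimethylallyl group into a prenyl group, so the prenyl lands on the future C8 and the freed phenol is the future O1. The order of the Wittig and Claisen events does not matter, because both paths converge on 10.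

Step 5
Reactants: 10 5,7-bis(methoxymethoxy)-8-(3-methylbut-2-en-1-yl)-2H-chromen-2-one
Product: 12 rac-2-ethoxy-5,7-bis(methoxymethoxy)-8-(3-methylbut-2-en-1-yl)-2H-chromene, via lactol 11 (not isolated)
Conditions: DIBAL-H (1.15 equiv), CH2Cl2, −78 °C; Rochelle salt; then EtOH, PPTS (cat.), 4 Å MS, rt
Reagents that add atoms: ethanol, CCO
Why: Partial reduction of a lactone to the lactol (the aluminium hemiacetal is stable at −78 °C), then acid-catalysed acetalisation through the strongly stabilised 5,7-dioxygenated benzopyrylium ion; the MOM ethers should tolerate PPTS at room temperature, and 12 is purified on base-washed silica.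

Step 6
Reactants: 13 3-bromo-5-methoxyphenol
Product: 14 1-bromo-3-methoxy-5-(methoxymethoxy)benzene
Conditions: MOMCl, i-Pr2NEt, CH2Cl2, 0 °C → rt
Reagents that add atoms: chloromethyl methyl ether, COCCl
Why: MOM ether formation on the only hydroxyl; the same protecting group as on ring A allows one final deprotection.

Step 7
Reactants: 14 1-bromo-3-methoxy-5-(methoxymethoxy)benzene
Product: 17 [3-methoxy-5-(methoxymethoxy)phenyl]boronic acid, via aryllithium 15 (not isolated), via lithium aryltriisopropoxyborate 16 (not isolated)
Conditions: B(Oi-Pr)3, then n-BuLi, THF/toluene, −78 °C; aq. HCl to pH 5, 0 °C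
Reagents that add atoms: triisopropyl borate, CC(C)OB(OC(C)C)OC(C)C; water, O
Why: Bromine–lithium exchange with in-situ borate quench, then hydrolysis; trapping 15 as it forms should prevent its equilibration to the position between the two oxygens, and the brief cold work-up at pH 5 should spare the MOM ether.

Step 8
Reactants: 12 rac-2-ethoxy-5,7-bis(methoxymethoxy)-8-(3-methylbut-2-en-1-yl)-2H-chromene; 17 [3-methoxy-5-(methoxymethoxy)phenyl]boronic acid
Product: 19 (2S)-2-[3-methoxy-5-(methoxymethoxy)phenyl]-5,7-bis(methoxymethoxy)-8-(3-methylbut-2-en-1-yl)-2H-chromene, via benzopyrylium borate ion pair 18 (not isolated)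
Conditions: Ni(cod)2 (10 mol%), TADDOL-derived phenylphosphonite (12 mol%, using the enantiomer that gives 2S), 17 (2 equiv), 1,4-dioxane, 23 °C, dark
Reagents that add atoms: none
Why: The boronic acid 17 acts as a Lewis acid on the ethoxy group, and ligated Ni(0) assists ionisation of the allylic acetal C2–O bond of 12; this gives the planar benzopyrylium, bound to nickel over C2–C3–C4 and paired with the aryl(ethoxy)borate (18), and aryl transfer from boron to nickel followed by C–C reductive elimination at C2 gives 19 and returns Ni(0). The closest known reaction type is the base-free nickel-catalysed Suzuki-type coupling of 2-ethoxy-2H-chromenes with arylboronic acids, including its enantioselective form with chiral monodentate phosphorus ligands, and the related enantioselective arylation of quinolinium and pyridinium ions. No ring is closed; the step forms the C2–C1' bond that joins the two halves. The C2 configuration of racemic 12 is erased on ionisation, both enantiomers give the same achiral cation, and the chiral ligand on nickel decides which face of C2 receives the aryl group, so the step is enantioconvergent and catalyst-controlled. The step needs C2 over C4 regioselectivity, which retention of conjugation between C3=C4 and ring A and shielding of C4 by the peri 5-OMOM group should secure; it needs the prenyl alkene to stay out, which is expected because it is trisubstituted, has no leaving group and binds Ni(0) weakly; and it needs the ligand-free pathway to be slow, which is expected because the ipso carbon of 17 is meta to both oxygens and is not nucleophilic without nickel.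

Step 9
Reactants: 19 (2S)-2-[3-methoxy-5-(methoxymethoxy)phenyl]-5,7-bis(methoxymethoxy)-8-(3-methylbut-2-en-1-yl)-2H-chromene
Product: 20 (2S)-2-[3-methoxy-5-(methoxymethoxy)phenyl]-5,7-bis(methoxymethoxy)-8-(3-methylbut-2-en-1-yl)-3,4-dihydro-2H-chromene
Conditions: 2-nitrobenzenesulfonohydrazide, Et3N, CH2Cl2, 23 °C, dark
Reagents that add atoms: none
Why: Diimide reduction (concerted syn transfer of H2 through a six-membered transition state); the cis-disubstituted C3=C4 bond should react well ahead of the trisubstituted prenyl alkene, and without a metal there is no hydrogenolysis of C2–O1 and no alkene migration, so C2 keeps its configuration.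

Step 10
Reactants: 20 (2S)-2-[3-methoxy-5-(methoxymethoxy)phenyl]-5,7-bis(methoxymethoxy)-8-(3-methylbut-2-en-1-yl)-3,4-dihydro-2H-chromene
Product: 21 (2S)-2-(3-hydroxy-5-methoxyphenyl)-8-(3-methylbut-2-en-1-yl)-3,4-dihydro-2H-chromene-5,7-diol
Conditions: HCl (3 M aq.), MeOH, 40 °C, Ar
Reagents that add atoms: none
Why: Acid-catalysed methanolysis of three aryl MOM acetals; the aryl methyl ether is inert, the meta-dioxygenated B ring does not stabilise a C2 cation so the stereocentre should hold, and the mild temperature is chosen to keep the prenyl alkene unprotonated.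

## Compound list

1 | 2,4,6-trihydroxybenzaldehyde | O=Cc1c(O)cc(O)cc1O | starting material
2 | 2-hydroxy-4,6-bis(methoxymethoxy)benzaldehyde | O=Cc1c(O)cc(OCOC)cc1OCOC | intermediate
3 | 3-chloro-3-methylbut-1-yne | C#CC(C)(C)Cl | starting material
4 | 4,6-bis(methoxymethoxy)-2-[(2-methylbut-3-yn-2-yl)oxy]benzaldehyde | O=Cc1c(OC(C)(C)C#C)cc(OCOC)cc1OCOC | intermediate
5 | 4,6-bis(methoxymethoxy)-2-[(2-methylbut-3-en-2-yl)oxy]benzaldehyde | O=Cc1c(OC(C)(C)C=C)cc(OCOC)cc1OCOC | intermediate
6 | ethyl (triphenylphosphoranylidene)acetate | CCOC(=O)C=P(c1ccccc1)(c1ccccc1)c1ccccc1 | starting material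
7 | ethyl (E)-3-{4,6-bis(methoxymethoxy)-2-[(2-methylbut-3-en-2-yl)oxy]phenyl}prop-2-enoate (not isolated) | CCOC(=O)/C=C/c1c(OC(C)(C)C=C)cc(OCOC)cc1OCOC | intermediate
8 | ethyl (E)-3-[2-hydroxy-4,6-bis(methoxymethoxy)-3-(3-methylbut-2-en-1-yl)phenyl]prop-2-enoate (not isolated) | CCOC(=O)/C=C/c1c(O)c(CC=C(C)C)c(OCOC)cc1OCOC | intermediate
9 | ethyl (Z)-3-[2-hydroxy-4,6-bis(methoxymethoxy)-3-(3-methylbut-2-en-1-yl)phenyl]prop-2-enoate (not isolated) | CCOC(=O)/C=C\c1c(O)c(CC=C(C)C)c(OCOC)cc1OCOC | intermediate
10 | 5,7-bis(methoxymethoxy)-8-(3-methylbut-2-en-1-yl)-2H-chromen-2-one | O=C1C=Cc2c(OCOC)cc(OCOC)c(CC=C(C)C)c2O1 | intermediate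
11 | rac-5,7-bis(methoxymethoxy)-8-(3-methylbut-2-en-1-yl)-2H-chromen-2-ol (not isolated) | OC1C=Cc2c(OCOC)cc(OCOC)c(CC=C(C)C)c2O1 | intermediate
12 | rac-2-ethoxy-5,7-bis(methoxymethoxy)-8-(3-methylbut-2-en-1-yl)-2H-chromene | CCOC1C=Cc2c(OCOC)cc(OCOC)c(CC=C(C)C)c2O1 | intermediate
13 | 3-bromo-5-methoxyphenol | COc1cc(O)cc(Br)c1 | starting material
14 | 1-bromo-3-methoxy-5-(methoxymethoxy)benzene | COCOc1cc(OC)cc(Br)c1 | intermediate
15 | [3-methoxy-5-(methoxymethoxy)phenyl]lithium (not isolated) | [Li]c1cc(OC)cc(OCOC)c1 | intermediate
16 | lithium triisopropoxy[3-methoxy-5-(methoxymethoxy)phenyl]borate (not isolated) | [Li+].CC(C)O[B-](OC(C)C)(OC(C)C)c1cc(OC)cc(OCOC)c1 | intermediate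
17 | [3-methoxy-5-(methoxymethoxy)phenyl]boronic acid | COCOc1cc(OC)cc(B(O)O)c1 | intermediate
18 | 5,7-bis(methoxymethoxy)-8-(3-methylbut-2-en-1-yl)chromenylium ethoxy(dihydroxy)[3-methoxy-5-(methoxymethoxy)phenyl]borate, nickel-bound ion pair (not isolated) | COCOc1cc(OCOC)c2ccc[o+]c2c1CC=C(C)C.CCO[B-](O)(O)c1cc(OC)cc(OCOC)c1 | intermediate
19 | (2S)-2-[3-methoxy-5-(methoxymethoxy)phenyl]-5,7-bis(methoxymethoxy)-8-(3-methylbut-2-en-1-yl)-2H-chromene | COCOc1cc(OC)cc([C@@H]2C=Cc3c(OCOC)cc(OCOC)c(CC=C(C)C)c3O2)c1 | intermediate
20 | (2S)-2-[3-methoxy-5-(methoxymethoxy)phenyl]-5,7-bis(methoxymethoxy)-8-(3-methylbut-2-en-1-yl)-3,4-dihydro-2H-chromene | COCOc1cc(OC)cc([C@@H]2CCc3c(OCOC)cc(OCOC)c(CC=C(C)C)c3O2)c1 | intermediate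
21 | (2S)-2-(3-hydroxy-5-methoxyphenyl)-8-(3-methylbut-2-en-1-yl)-3,4-dihydro-2H-chromene-5,7-diol | COc1cc(O)cc([C@@H]2CCc3c(O)cc(O)c(CC=C(C)C)c3O2)c1 | target

## Step count and least certain steps

Total: 10 steps. Longest linear sequence: 8 steps (steps 1, 2, 3, 4, 5, 8, 9, 10); the B-ring branch (steps 6 and 7) joins at step 8.

**Step 8 (key step).** The most likely failure is erosion of enantioselectivity. The 5,7-dioxygenated benzopyrylium ionises very easily and may leave the chiral nickel environment, or react through a ligand-poor nickel species, before aryl transfer. Slow transmetalation next to the 8-substituent and some arylation at C4 are further possibilities. Fallback: the stereocentre is set by reagent-controlled ketone reduction and the ring is closed at O1–C2. The fallback sets out from coumarin 10 and bromide 14 and returns at 20, so it also replaces steps 5, 7 and 9. Conjugate reduction of 10 with a catalytic copper hydride (Cu(OAc)2, phosphine, silane) should give the dihydrocoumarin F1 without touching the prenyl alkene. Opening of F1 with N,O-dimethylhydroxylamine hydrochloride and i-PrMgCl should give the N-methoxy-N-methylamide F2. Addition of aryllithium 15 (from 14 and n-BuLi, in excess to allow for the phenoxide) should give the ketone F3. Corey–Bakshi–Shibata reduction with the (S)-oxazaborolidine and BH3·SMe2 should give the (R)-alcohol F4. Mitsunobu cyclisation (PPh3, DIAD, THF, 0 °C) should then close O1–C2 with inversion to give 20.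

**Step 9.** Two processes threaten this step. The first is competing reduction of the prenyl alkene, since diimide discriminates only by degree of substitution. The second is racemisation of 19 before it is reduced, by reversible 6π-electrocyclic opening of the 2H-chromene to its ortho-quinone methide dienone under light or heat. Fallback: selectivity by cation stability instead of sterics, from 19 back to 20. Treatment of 19 with diethyl 2,6-dimethyl-1,4-dihydropyridine-3,5-dicarboxylate (Hantzsch ester) and catalytic diphenyl phosphate in CH2Cl2 at 0 °C should protonate C3. This gives the 4-chromanyl cation F5, stabilised by the oxygens at C5, C7 and C8a, which takes hydride at C4. The prenyl alkene would have to form a much less stabilised tertiary cation and should not react with so weak an acid, and C2 is not part of the cation. The fallback given for step 8 bypasses this step altogether.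

**Step 4.** The tertiary allyl ether may ionise and lose its C5 unit as a diene before the [3,3] shift. The E-cinnamate may fail to isomerise fully. The MOM ethers are exposed to 210 °C. Fallback: the alkene geometry is set kinetically, so no thermal isomerisation is needed; the fallback sets out from 5 and returns at 10. Still–Gennari olefination of 5 (methyl bis(2,2,2-trifluoroethyl)phosphonoacetate, KHMDS, 18-crown-6, THF, −78 °C) should give the (Z)-cinnamate ether F6. Heating F6 to about 120 °C in toluene should effect the Claisen rearrangement to the (Z)-hydroxycinnamate F7, whose phenol sits next to the ester and should lactonise at once to 10.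

**Step 10.** Protonation of the prenyl alkene may lead to ring closure by O7 (a second chromane ring) or to addition of solvent, and the free triphenol may oxidise. Fallback: a non-protic, buffered trans-protection, from 20 back to 21. TMSOTf and 2,2'-bipyridyl in CH2Cl2 at 0 °C should convert the three aryl MOM ethers into the tris(trimethylsilyl) ether F8. Stirring F8 with water at room temperature should release 21 under neutral conditions.

## Further compounds

F1 | step 8 | 5,7-bis(methoxymethoxy)-8-(3-methylbut-2-en-1-yl)-3,4-dihydro-2H-chromen-2-one | O=C1CCc2c(OCOC)cc(OCOC)c(CC=C(C)C)c2O1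
F2 | step 8 | 3-[2-hydroxy-4,6-bis(methoxymethoxy)-3-(3-methylbut-2-en-1-yl)phenyl]-N-methoxy-N-methylpropanamide | CON(C)C(=O)CCc1c(O)c(CC=C(C)C)c(OCOC)cc1OCOC
F3 | step 8 | 3-[2-hydroxy-4,6-bis(methoxymethoxy)-3-(3-methylbut-2-en-1-yl)phenyl]-1-[3-methoxy-5-(methoxymethoxy)phenyl]propan-1-one | COCOc1cc(OC)cc(C(=O)CCc2c(O)c(CC=C(C)C)c(OCOC)cc2OCOC)c1
F4 | step 8 | (1R)-3-[2-hydroxy-4,6-bis(methoxymethoxy)-3-(3-methylbut-2-en-1-yl)phenyl]-1-[3-methoxy-5-(methoxymethoxy)phenyl]propan-1-ol | COCOc1cc(OC)cc([C@H](O)CCc2c(O)c(CC=C(C)C)c(OCOC)cc2OCOC)c1
F5 | step 9 | (2S)-2-[3-methoxy-5-(methoxymethoxy)phenyl]-5,7-bis(methoxymethoxy)-8-(3-methylbut-2-en-1-yl)-3,4-dihydro-2H-chromen-4-ylium (not isolated) | COCOc1cc(OC)cc([C@@H]2C[CH+]c3c(OCOC)cc(OCOC)c(CC=C(C)C)c3O2)c1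
F6 | step 4 | methyl (Z)-3-{4,6-bis(methoxymethoxy)-2-[(2-methylbut-3-en-2-yl)oxy]phenyl}prop-2-enoate | COC(=O)/C=C\c1c(OC(C)(C)C=C)cc(OCOC)cc1OCOC
F7 | step 4 | methyl (Z)-3-[2-hydroxy-4,6-bis(methoxymethoxy)-3-(3-methylbut-2-en-1-yl)phenyl]prop-2-enoate (not isolated) | COC(=O)/C=C\c1c(O)c(CC=C(C)C)c(OCOC)cc1OCOC
F8 | step 10 | (2S)-2-[3-methoxy-5-(trimethylsilyloxy)phenyl]-8-(3-methylbut-2-en-1-yl)-5,7-bis(trimethylsilyloxy)-3,4-dihydro-2H-chromene | COc1cc(O[Si](C)(C)C)cc([C@@H]2CCc3c(O[Si](C)(C)C)cc(O[Si](C)(C)C)c(CC=C(C)C)c3O2)c1
A1 | alternative 1 | (E)-1-[2-hydroxy-4,6-bis(methoxymethoxy)-3-(3-methylbut-2-en-1-yl)phenyl]-3-[3-methoxy-5-(methoxymethoxy)phenyl]prop-2-en-1-one | COCOc1cc(OC)cc(/C=C/C(=O)c2c(O)c(CC=C(C)C)c(OCOC)cc2OCOC)c1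
A2 | alternative 1 | (2S)-2-[3-methoxy-5-(methoxymethoxy)phenyl]-5,7-bis(methoxymethoxy)-8-(3-methylbut-2-en-1-yl)-2,3-dihydro-4H-chromen-4-one | COCOc1cc(OC)cc([C@@H]2CC(=O)c3c(OCOC)cc(OCOC)c(CC=C(C)C)c3O2)c1
A3 | alternative 2 | 2-(hydroxymethyl)-3,5-bis(methoxymethoxy)-6-(3-methylbut-2-en-1-yl)phenol | OCc1c(O)c(CC=C(C)C)c(OCOC)cc1OCOC
A4 | alternative 2 | 3,5-bis(methoxymethoxy)-6-methylidene-2-(3-methylbut-2-en-1-yl)cyclohexa-2,4-dien-1-one | C=C1C(=O)C(CC=C(C)C)=C(OCOC)C=C1OCOC
A5 | alternative 2 | 1-ethenyl-3-methoxy-5-(methoxymethoxy)benzene | C=Cc1cc(OC)cc(OCOC)c1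
A6 | alternative 3 | 2-[3-methoxy-5-(methoxymethoxy)phenyl]-5,7-bis(methoxymethoxy)-4H-chromene | COCOc1cc(OC)cc(C2=CCc3c(OCOC)cc(OCOC)cc3O2)c1
A7 | alternative 3 | (2S)-2-[3-methoxy-5-(methoxymethoxy)phenyl]-5,7-bis(methoxymethoxy)-3,4-dihydro-2H-chromene | COCOc1cc(OC)cc([C@@H]2CCc3c(OCOC)cc(OCOC)cc3O2)c1
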